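## Retrosynthetic overview

- The target comes from its hydroquinone by O-sulfation, and the hydroquinone from its dimethyl ether; the key cut is the C13–C14 bond at the tertiary carbinol, made by cathodic ketyl–olefin coupling of a vinyl decalin with a bicyclic ether ketone.
- The vinyl decalin comes from andrographolide: rings A and B with their three stereocentres are bought; the side chain is cut back to C11 and arylated, C3 is deoxygenated, and C19 becomes the vinyl group.
- The bicyclic ketone comes from (S)-carvone: ring C is bought; two α′-alkylations set the quaternary carbon, the isopropenyl group is converted into the O–CMe2 unit of ring D, and hydrogenation sets the α-methyl.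
- Ring order: A/B and C from the pool, arene attached (step 3), ring D closed (step 11), halves joined (step 13), then deprotection and sulfation.

Assumption: the target is drawn as the neutral bis(hydrogen sulfate); it is made and handled as its disodium salt, and the final compound is written in the neutral form of the given SMILES. Labdane numbering of andrographolide (C1–C20) is used for the decalin part and 1-benzoxepine numbering for the bicyclic ether.

## Route

**Step 1**
Reactants: 1 andrographolide
Product: 2 14-deoxy-11,12-didehydroandrographolide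
Conditions: Al2O3 (neutral), pyridine, reflux
Reagents that add atoms: none
Why: Vinylogous base-mediated dehydration (1,4-elimination of the allylic C14 hydroxyl through the extended lactone enolate) gives the conjugated 11E-diene without touching any decalin stereocentre.

**Step 2**
Reactants: 2 14-deoxy-11,12-didehydroandrographolide
Product: 4 conjugated enal 3,19-dihydroxy-12,13,14,15,16-pentanor-ent-labd-8-en-11-al, via exocyclic-alkene aldehyde 3 (not isolated)
Conditions: K2OsO4·2H2O (2 mol %), NaIO4 (2.2 equiv), 2,6-lutidine, dioxane/H2O, 0 °C to rt; extract; DBU (0.2 equiv), CH2Cl2, rt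
Reagents that add atoms: sodium periodate, [Na+].[O-]I(=O)(=O)=O
Why: Lemieux–Johnson cleavage: the osmium catalyst should dihydroxylate the unhindered trans-disubstituted 11,12-alkene in preference to the hindered exocyclic 8(17)-methylidene and the electron-poor butenolide alkene, periodate cuts the diol to the C11 aldehyde, and DBU then moves the alkene into conjugation (dienolate reprotonation at C17), which removes the C9 stereocentre on purpose.

**Step 3**
Reactants: 4 conjugated enal; 5 2-bromo-1,4-dimethoxybenzene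
Product: 7 11-(2,5-dimethoxyphenyl)-12,13,14,15,16-pentanor-ent-labd-8-ene-3,11,19-triol, via (2,5-dimethoxyphenyl)lithium 6 (not isolated)
Conditions: 5 (3.6 equiv), n-BuLi (3.5 equiv), THF, −78 °C; then 4, −78 to 0 °C; NH4Cl (aq)
Reagents that add atoms: none
Why: Bromine–lithium exchange followed by 1,2-addition of the aryllithium to the hindered enal (two equivalents are used up as base by the free hydroxyls); the new C11 carbinol centre forms as an epimer mixture that is erased in step 4.

**Step 4**
Reactants: 7 allylic benzylic triol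
Product: 8 11-(2,5-dimethoxyphenyl)-12,13,14,15,16-pentanor-ent-labd-8-ene-3,19-diol
Conditions: Et3SiH, CF3CO2H, CH2Cl2, −40 to 0 °C; then K2CO3, MeOH
Reagents that add atoms: none
Why: Ionic hydrogenation: ionisation gives a benzylic/allylic cation stabilised by the dimethoxyarene, and hydride is delivered to the less hindered benzylic terminus C11, which keeps the tetrasubstituted 8,9-alkene; methanolysis cleaves any trifluoroacetate esters.

**Step 5**
Reactants: 8 3,19-diol
Product: 9 11-(2,5-dimethoxyphenyl)-3-oxo-12,13,14,15,16-pentanor-ent-labd-8-en-19-al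
Conditions: Dess–Martin periodinane (2.5 equiv), NaHCO3, CH2Cl2, rt
Reagents that add atoms: none
Why: Dess–Martin oxidation of the secondary and the neopentyl primary alcohol; the carbon between the two carbonyls (C4) is quaternary, so it cannot enolise or epimerise.

**Step 6**
Reactants: 9 keto aldehyde
Product: 10 11-(2,5-dimethoxyphenyl)-19-methylidene-12,13,14,15,16-pentanor-ent-labd-8-en-3-one (C4 carries methyl and vinyl)
Conditions: Ph3PCH3Br, KOt-Bu, THF, 0 °C; then crude 9, 0 °C to rt
Reagents that add atoms: methyltriphenylphosphonium bromide, C[P+](c1ccccc1)(c1ccccc1)c1ccccc1.[Br-]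
Why: Wittig methylenation, selective for the aldehyde over the hindered C3 ketone; the non-enolisable keto aldehyde is used crude and cold to limit deformylation.

**Step 7**
Reactants: 10 vinyl ketone
Product: 12 2-{[(4aR,5S,8aR)-5-ethenyl-2,5,8a-trimethyl-3,4,4a,5,6,7,8,8a-octahydronaphthalen-1-yl]methyl}-1,4-dimethoxybenzene, via hydrazone 11 (not isolated)
Conditions: N2H4·H2O, KOH, diethylene glycol, 130 °C then 200 °C, under argon
Reagents that add atoms: none
Why: Wolff–Kishner reduction (Huang-Minlon procedure) of the C3 ketone through hydrazone 11; C4 is quaternary, so the vinyl group cannot migrate and no stereocentre is at risk.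

**Step 8**
Reactants: 13 (S)-(+)-carvone
Product: 15 (5S,6R)-2-methyl-5-(prop-1-en-2-yl)-6-(prop-2-en-1-yl)cyclohex-2-en-1-one, via lithium dienolate 14 (not isolated)
Conditions: LiN(i-Pr)2, THF, −78 °C; allyl bromide, −78 to 0 °C
Reagents that add atoms: allyl bromide, C=CCBr
Why: Kinetic α′-deprotonation gives the cross-conjugated dienolate, which is allylated (enolate alkylation) mainly anti to the isopropenyl group; the C6 configuration does not matter because it is re-made in step 9.

**Step 9**
Reactants: 15 6-allylcarvone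
Product: 17 (5R,6S)-2,6-dimethyl-5-(prop-1-en-2-yl)-6-(prop-2-en-1-yl)cyclohex-2-en-1-one, via lithium dienolate 16 (not isolated)
Conditions: LiN(i-Pr)2, THF, −78 °C; MeI, DMPU, −78 to 0 °C
Reagents that add atoms: iodomethane, CI
Why: Second α′-enolate alkylation: iodomethane approaches the dienolate anti to the C5 isopropenyl group, so methyl ends trans and allyl cis to it, which sets the quaternary C6 (6S) under control of the carvone stereocentre.

**Step 10**
Reactants: 17 6-allyl-6-methylcarvone
Product: 18 (5S,6S)-2,6-dimethyl-6-(prop-2-en-1-yl)-5-{2-[(triethylsilyl)peroxy]propan-2-yl}cyclohex-2-en-1-one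
Conditions: Co(acac)2 (10 mol %), O2 (1 atm), Et3SiH (2 equiv), ClCH2CH2Cl, rt
Reagents that add atoms: dioxygen, O=O; triethylsilane, CC[SiH](CC)CC
Why: Isayama–Mukaiyama peroxidation: the cobalt hydride transfers a hydrogen atom to the 1,1-disubstituted alkene (Markovnikov tertiary radical), and O2 and the silane cap it as the silyl peroxide; the monosubstituted allyl group and the electron-poor enone react more slowly, and C5 is untouched.

**Step 11**
Reactants: 18 tertiary silyl peroxide
Product: 19 (5aS,9aS)-2,2,5a,7-tetramethyl-3,5a,9,9a-tetrahydro-1-benzoxepin-6(2H)-one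
Conditions: Tf2NH (10 mol %), (CF3)2CHOH/CH2Cl2 (1:4), 4 Å molecular sieves, −40 to 0 °C
Reagents that add atoms: none
Why: Proposed new method: the acid ionises the silyl peroxide O–O bond with 1,2-shift of the ring carbon from carbon to oxygen (Hock/Criegee rearrangement; the secondary alkyl migrates in preference to methyl and with retention, so C9a keeps the carvone configuration), and the resulting 2-alkoxyprop-2-yl cation, held cis to the allyl group on the neighbouring quaternary carbon, is captured by the terminal alkene carbon in a 7-endo oxonium-ene (Prins-type) closure with loss of the allylic proton instead of being hydrolysed to acetone, so that O1, C2 and both C2 methyls of ring D come from the isopropenyl group and O2 and C3–C5 from the allyl group; the closest known reactions are the Hock cleavage of tertiary hydroperoxides and Prins or oxonium-ene cyclisations of oxocarbenium ions made from acetals, which have not been coupled in this way or used to close an oxepane; no new stereocentre is formed.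

**Step 12**
Reactants: 19 bicyclic dienone ether
Product: 20 (5aS,7R,9aS)-2,2,5a,7-tetramethyloctahydro-1-benzoxepin-6(2H)-one
Conditions: H2 (1 atm), 10% Pd/C, EtOAc, rt
Reagents that add atoms: none
Why: Heterogeneous catalytic hydrogenation of both alkenes; hydrogen is expected to add to the enone from the convex β face, opposite the cis-fused oxepane whose C5a–C5 and C9a–O bonds shield the α face, which places the C7 methyl α (7R), cis to the ring oxygen.

**Step 13**
Reactants: 12 vinyl decalin; 20 bicyclic ketone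
Product: 21 (5aS,6R,7R,9aS)-6-{2-[(1S,4aR,8aR)-5-[(2,5-dimethoxyphenyl)methyl]-1,4a,6-trimethyl-1,2,3,4,4a,7,8,8a-octahydronaphthalen-1-yl]ethyl}-2,2,5a,7-tetramethyldecahydro-1-benzoxepin-6-ol
Conditions: undivided cell, Zn anode, Sn cathode, n-Bu4NBr, DMF, 10 mA (about 3 F/mol of 12), rt; 20 (2.5 equiv, excess recovered); NH4Cl (aq)
Reagents that add atoms: none
Why: Electroreductive ketone–olefin coupling: the cathodically formed ketyl radical anion of 20 adds to the terminal carbon of the unactivated vinyl group and the secondary radical is reduced and protonated; in the chair of 20 with axial C5a methyl and axial C9a–O bond, a zinc ion bridging the ketyl oxygen and the syn-axial ring oxygen should hold the oxygen on the α face and block axial attack, so the new C–C bond forms equatorially, trans to the C7 methyl, giving the axial 6R hydroxyl.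

**Step 14**
Reactants: 21 coupled dimethyl ether
Product: 23 hydroquinone 2-{[...]methyl}benzene-1,4-diol (21 with both OMe replaced by OH), via benzoquinone 22 (not isolated)
Conditions: (NH4)2Ce(NO3)6 (2.5 equiv), MeCN/H2O, 0 °C; then Na2S2O4 (aq), EtOAc, rt
Reagents that add atoms: water, O
Why: Oxidative demethylation of the hydroquinone dimethyl ether to the quinone followed by dithionite reduction; the tertiary alcohol, the ether ring and the tetrasubstituted alkene should survive these brief, cold conditions.

**Step 15**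
Reactants: 23 hydroquinone
Product: 24 target bis(hydrogen sulfate)
Conditions: SO3·pyridine (6 equiv), pyridine, rt; Na2CO3 (aq), reverse-phase chromatography (disodium salt)
Reagents that add atoms: sulfur trioxide pyridine complex, O=S(=O)=O.c1ccncc1
Why: O-Sulfation of the two phenols with the SO3·pyridine complex; the hindered axial tertiary alcohol is not sulfated at room temperature, and no stereocentre is touched.

## Compound list

1 | andrographolide | C[C@@]12CC[C@H]([C@@]([C@H]1CCC(=C)[C@H]2C/C=C/3\[C@@H](COC3=O)O)(C)CO)O | starting material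
2 | 14-deoxy-11,12-didehydroandrographolide (11E; decalin as in 1) | C[C@@]12CC[C@H]([C@@]([C@H]1CCC(=C)[C@H]2/C=C/C3=CCOC3=O)(C)CO)O | intermediate
3 | (1R,4aS,5R,6R,8aR)-6-hydroxy-5-(hydroxymethyl)-5,8a-dimethyl-2-methylidenedecahydronaphthalene-1-carbaldehyde (not isolated) | C[C@@]12CC[C@H]([C@@]([C@H]1CCC(=C)[C@H]2C=O)(C)CO)O | intermediate
4 | (4aS,5R,6R,8aR)-6-hydroxy-5-(hydroxymethyl)-2,5,8a-trimethyl-3,4,4a,5,6,7,8,8a-octahydronaphthalene-1-carbaldehyde | C[C@@]12CC[C@H]([C@@]([C@H]1CCC(C)=C2C=O)(C)CO)O | intermediate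
5 | 2-bromo-1,4-dimethoxybenzene | COc1ccc(OC)c(Br)c1 | starting material
6 | (2,5-dimethoxyphenyl)lithium (not isolated) | [Li]c1cc(OC)ccc1OC | intermediate
7 | 11-(2,5-dimethoxyphenyl)-12,13,14,15,16-pentanor-ent-labd-8-ene-3,11,19-triol (both C11 epimers; C3, C4, C5, C10 as in 1) | C[C@@]12CC[C@H]([C@@]([C@H]1CCC(C)=C2C(O)c3cc(OC)ccc3OC)(C)CO)O | intermediate
8 | 11-(2,5-dimethoxyphenyl)-12,13,14,15,16-pentanor-ent-labd-8-ene-3,19-diol (C3, C4, C5, C10 as in 1) | C[C@@]12CC[C@H]([C@@]([C@H]1CCC(C)=C2Cc3cc(OC)ccc3OC)(C)CO)O | intermediate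
9 | 11-(2,5-dimethoxyphenyl)-3-oxo-12,13,14,15,16-pentanor-ent-labd-8-en-19-al (C4, C5, C10 as in 1) | C[C@@]12CCC(=O)[C@@]([C@H]1CCC(C)=C2Cc3cc(OC)ccc3OC)(C)C=O | intermediate
10 | 11-(2,5-dimethoxyphenyl)-19-methylidene-12,13,14,15,16-pentanor-ent-labd-8-en-3-one (C4 bears β-methyl and α-vinyl) | C[C@@]12CCC(=O)[C@@]([C@H]1CCC(C)=C2Cc3cc(OC)ccc3OC)(C)C=C | intermediate
11 | hydrazone of ketone 10 (not isolated) | C[C@@]12CCC(=NN)[C@@]([C@H]1CCC(C)=C2Cc3cc(OC)ccc3OC)(C)C=C | intermediate
12 | 2-{[(4aR,5S,8aR)-5-ethenyl-2,5,8a-trimethyl-3,4,4a,5,6,7,8,8a-octahydronaphthalen-1-yl]methyl}-1,4-dimethoxybenzene | C[C@@]12CCC[C@@]([C@H]1CCC(C)=C2Cc3cc(OC)ccc3OC)(C)C=C | intermediate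
13 | (S)-(+)-carvone | CC1=CC[C@@H](CC1=O)C(=C)C | starting material
14 | lithium (3S)-6-methyl-3-(prop-1-en-2-yl)cyclohexa-1,5-dien-1-olate (not isolated) | CC1=CC[C@@H](C=C1O[Li])C(=C)C | intermediate
15 | (5S,6R)-2-methyl-5-(prop-1-en-2-yl)-6-(prop-2-en-1-yl)cyclohex-2-en-1-one | O=C1C(C)=CC[C@H](C(C)=C)[C@H]1CC=C | intermediate
16 | lithium (3R)-6-methyl-3-(prop-1-en-2-yl)-2-(prop-2-en-1-yl)cyclohexa-1,5-dien-1-olate (not isolated) | CC1=CC[C@H](C(C)=C)C(CC=C)=C1O[Li] | intermediate
17 | (5R,6S)-2,6-dimethyl-5-(prop-1-en-2-yl)-6-(prop-2-en-1-yl)cyclohex-2-en-1-one | O=C1C(C)=CC[C@H](C(C)=C)[C@]1(C)CC=C | intermediate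
18 | (5S,6S)-2,6-dimethyl-6-(prop-2-en-1-yl)-5-{2-[(triethylsilyl)peroxy]propan-2-yl}cyclohex-2-en-1-one | O=C1C(C)=CC[C@H](C(C)(C)OO[Si](CC)(CC)CC)[C@]1(C)CC=C | intermediate
19 | (5aS,9aS)-2,2,5a,7-tetramethyl-3,5a,9,9a-tetrahydro-1-benzoxepin-6(2H)-one (cis-fused) | O=C1C(C)=CC[C@@H]2OC(C)(C)CC=C[C@@]21C | intermediate
20 | (5aS,7R,9aS)-2,2,5a,7-tetramethyloctahydro-1-benzoxepin-6(2H)-one (cis-fused) | O=C1[C@H](C)CC[C@@H]2OC(C)(C)CCC[C@@]21C | intermediate
21 | (5aS,6R,7R,9aS)-6-{2-[(1S,4aR,8aR)-5-[(2,5-dimethoxyphenyl)methyl]-1,4a,6-trimethyl-1,2,3,4,4a,7,8,8a-octahydronaphthalen-1-yl]ethyl}-2,2,5a,7-tetramethyldecahydro-1-benzoxepin-6-ol | CC1=C(Cc2cc(OC)ccc2OC)[C@]2(C)CCC[C@@](C)(CC[C@@]3(O)[C@H](C)CC[C@@H]4OC(C)(C)CCC[C@@]43C)[C@H]2CC1 | intermediate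
22 | 2-substituted 1,4-benzoquinone from 21 (same terpenoid part; not isolated) | CC1=C(CC5=CC(=O)C=CC5=O)[C@]2(C)CCC[C@@](C)(CC[C@@]3(O)[C@H](C)CC[C@@H]4OC(C)(C)CCC[C@@]43C)[C@H]2CC1 | intermediate
23 | 2-substituted benzene-1,4-diol (hydroquinone; same terpenoid part as 21) | CC1=C(Cc2cc(O)ccc2O)[C@]2(C)CCC[C@@](C)(CC[C@@]3(O)[C@H](C)CC[C@@H]4OC(C)(C)CCC[C@@]43C)[C@H]2CC1 | intermediate
24 | CNP0125037.3, the 1,4-bis(hydrogen sulfate) of hydroquinone 23 | CC1=C(Cc2cc(OS(=O)(=O)O)ccc2OS(=O)(=O)O)[C@]2(C)CCC[C@@](C)(CC[C@@]3(O)[C@H](C)CC[C@@H]4OC(C)(C)CCC[C@@]43C)[C@H]2CC1 | target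

## Step count and risks

Total steps: 15 (steps 1–7 decalin half, steps 8–12 bicyclic ketone, steps 13–15 union and endgame). Longest linear sequence: 10 steps (1–7, 13–15) from andrographolide.

Three steps most likely to fail:

1. Step 11 (the proposed new step). The Hock cation may be hydrolysed or lose a proton to the enol ether before the allyl group traps it. The fallback uses known chemistry and sets out from 18. Acid-catalysed Hock cleavage in wet solvent (TsOH·H2O, THF/H2O) gives the hydroxy enone F1 and acetone. Acid-catalysed etherification with 2-methylbut-3-en-2-yl 2,2,2-trichloroacetimidate (cat. CF3SO3H, cyclohexane/CH2Cl2) gives the tertiary allyl ether F2. Ring-closing metathesis (second-generation Grubbs catalyst, CH2Cl2, 40 °C) closes ring D as the 3,4-alkene isomer F3. Hydrogenation of both alkenes (H2, 5% Rh/Al2O3, EtOAc, chosen to avoid allylic C–O hydrogenolysis) comes back to the route at 20.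

2. Step 13. The hindered ketyl may simply be reduced to the secondary alcohol, and 20 may epimerise at C7 under the cathodic conditions. The fallback reverses the polarity and sets out from 12. Hydroboration (9-BBN, THF; NaOH, H2O2) gives the primary alcohol F4; I2, PPh3 and imidazole give the iodide F5; t-BuLi (2.1 equiv, Et2O/pentane, −78 °C) gives the alkyllithium F6. This is transmetallated with CeCl3 and added to 20 at −78 °C. Equatorial attack, away from the syn-axial ring oxygen, gives the same carbinol, and the route is rejoined at 21.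

3. Step 6. The β-keto aldehyde 9 may deformylate or be methylenated poorly at the hindered axial aldehyde. The fallback removes the C3 oxygen first and sets out from 8. 1,1′-Thiocarbonyldiimidazole (DMAP, toluene, 90 °C) gives the cyclic 3,19-thionocarbonate F7. Bu3SnH and AIBN (toluene, 110 °C; then NaOH, MeOH) cleave the secondary C3–O bond (Barton–McCombie deoxygenation through the more stable secondary radical) and leave the 19-alcohol F8. Dess–Martin oxidation gives the neopentyl aldehyde F9, and Wittig methylenation (Ph3PCH3Br, KOt-Bu, THF) comes back to the route at 12, replacing steps 5 to 7.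

## Further compounds

F1 | step 11 | (5S,6S)-5-hydroxy-2,6-dimethyl-6-(prop-2-en-1-yl)cyclohex-2-en-1-one | O=C1C(C)=CC[C@H](O)[C@]1(C)CC=C
F2 | step 11 | (5S,6S)-2,6-dimethyl-5-[(2-methylbut-3-en-2-yl)oxy]-6-(prop-2-en-1-yl)cyclohex-2-en-1-one | O=C1C(C)=CC[C@H](OC(C)(C)C=C)[C@]1(C)CC=C
F3 | step 11 | (5aS,9aS)-2,2,5a,7-tetramethyl-5,5a,9,9a-tetrahydro-1-benzoxepin-6(2H)-one | O=C1C(C)=CC[C@@H]2OC(C)(C)C=CC[C@@]21C
F4 | step 13 | 2-[(1S,4aR,8aR)-5-[(2,5-dimethoxyphenyl)methyl]-1,4a,6-trimethyl-1,2,3,4,4a,7,8,8a-octahydronaphthalen-1-yl]ethan-1-ol | C[C@@]12CCC[C@@]([C@H]1CCC(C)=C2Cc3cc(OC)ccc3OC)(C)CCO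
F5 | step 13 | primary iodide from F4 (CH2CH2I on C4 of the decalin) | C[C@@]12CCC[C@@]([C@H]1CCC(C)=C2Cc3cc(OC)ccc3OC)(C)CCI
F6 | step 13 | alkyllithium from F5 (CH2CH2Li on C4 of the decalin) | C[C@@]12CCC[C@@]([C@H]1CCC(C)=C2Cc3cc(OC)ccc3OC)(C)CC[Li]
F7 | step 6 | cyclic 3,19-thionocarbonate of diol 8 | C[C@@]12CC[C@H]([C@@]([C@H]1CCC(C)=C2Cc3cc(OC)ccc3OC)(C)CO4)OC4=S
F8 | step 6 | 11-(2,5-dimethoxyphenyl)-12,13,14,15,16-pentanor-ent-labd-8-en-19-ol | C[C@@]12CCC[C@@]([C@H]1CCC(C)=C2Cc3cc(OC)ccc3OC)(C)CO
F9 | step 6 | 11-(2,5-dimethoxyphenyl)-12,13,14,15,16-pentanor-ent-labd-8-en-19-al | C[C@@]12CCC[C@@]([C@H]1CCC(C)=C2Cc3cc(OC)ccc3OC)(C)C=O
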